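**Retrosynthetic overview**

1. Last bond: the methylene bridge, made by adding the ring CH of propionylfilicinic acid 21 to an o-quinone methide from chromene 19; 21 comes from flopropione 20 by dearomatising gem-dimethylation, so the filicinic ring is a dearomatised benzene ring.
2. The C8 acetyl group is put on chromene 16 by lithiation of its only aromatic C–H.
3. The pyran ring is the only ring built on the route: aryne 13 and prenal 12 give chromene 16 in one operation (formal [2+2] of the C=O across the aryne, 4π ring opening, oxa-6π ring closure); the benzene ring is that of resorcinol.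
4. Enabling feature: the pyran oxygen O1 and the vinylic carbon C4 sit on the adjacent ring-fusion carbons C8a and C4a of the phloroglucinol ring, and C2 is a gem-dimethyl carbon, so O1–C8a and C4–C4a are the carbonyl group of prenal laid across an aryne bond; the oxygen on C5, next to C4a, polarises that aryne.
5. Aryne precursor 11 comes from resorcinol: MOM protection, lithiation/methoxymethylation (future bridge carbon, blocks C6), C–H borylation/oxidation (the oxygen that later leaves as triflate), bromination, retro-Brook silyl shift/triflation.

Key step: step 6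

Remark: the target has no stereocentre, and its filicinic ring is drawn as one of several equilibrating enol tautomers; the route is planned for that compound. Chromene positions are numbered O1, C2, C3, C4, C4a, C5 to C8, C8a throughout.

**Route**

Step 1
Reactants: 1 resorcinol
Product: 2 1,3-bis(methoxymethoxy)benzene
Conditions: NaH (2.4 equiv), MOMCl (2.4 equiv), DMF, 0 °C → rt
Reagents that add atoms: chloromethyl methyl ether, COCCl
Why: Double O-alkylation of the phenoxide (Williamson ether synthesis) should protect both hydroxyl groups as MOM ethers; no stereocentre is formed.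

Step 2
Reactants: 2 1,3-bis(methoxymethoxy)benzene
Product: 4 2-(methoxymethyl)-1,3-bis(methoxymethoxy)benzene, via aryllithium 3 (not isolated)
Conditions: n-BuLi (1.1 equiv), THF, 0 °C; MOMCl (1.3 equiv), −78 °C → rt
Reagents that add atoms: chloromethyl methyl ether, COCCl
Why: Directed ortho-metalation occurs at the carbon flanked by both OMOM groups, and the aryllithium is alkylated by the chloromethyl ether to place the future bridge carbon as a benzylic methyl ether; no stereocentre is formed.

Step 3
Reactants: 4 2-(methoxymethyl)-1,3-bis(methoxymethoxy)benzene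
Product: 6 4-(methoxymethyl)-3,5-bis(methoxymethoxy)phenol, via arylboronate 5 (not isolated)
Conditions: [Ir(OMe)(cod)]2 (1.5 mol %), dtbpy (3 mol %), HBpin (1.5 equiv), THF, 80 °C; then 30% H2O2, 2 M NaOH, THF, 0 °C
Reagents that add atoms: hydrogen peroxide, OO
Why: Sterically controlled iridium-catalysed C–H borylation should select the only C–H without an ortho substituent, and oxidation of the C–B bond with 1,2-aryl shift to oxygen then gives the phenol; no stereocentre is formed.

Step 4
Reactants: 6 4-(methoxymethyl)-3,5-bis(methoxymethoxy)phenol
Product: 7 2-bromo-4-(methoxymethyl)-3,5-bis(methoxymethoxy)phenol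
Conditions: NBS (1.0 equiv), CH2Cl2, −78 → −40 °C
Reagents that add atoms: N-bromosuccinimide, O=C1CCC(=O)N1Br
Why: Electrophilic aromatic bromination can only occur at one of the two equivalent free positions ortho to the hydroxyl group, so the regiochemistry is fixed and one equivalent at low temperature should hold it at monobromination; no stereocentre is formed.

Step 5
Reactants: 7 2-bromo-4-(methoxymethyl)-3,5-bis(methoxymethoxy)phenol
Product: 11 4-(methoxymethyl)-3,5-bis(methoxymethoxy)-2-(trimethylsilyl)phenyl trifluoromethanesulfonate, via silyl ether 8 (not isolated), via aryllithium 9 (not isolated), via lithium phenolate 10 (not isolated)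
Conditions: HMDS, THF, 65 °C, then evaporation; n-BuLi (1.1 equiv), THF, −78 °C; Tf2O (1.2 equiv), −78 → 0 °C
Reagents that add atoms: hexamethyldisilazane, C[Si](C)(C)N[Si](C)(C)C; trifluoromethanesulfonic anhydride, O=S(=O)(OS(=O)(=O)C(F)(F)F)C(F)(F)F
Why: O-silylation, bromine–lithium exchange, anionic 1,3 O→C silyl shift (retro-Brook rearrangement) and O-triflation of the resulting phenolate should give the ortho-silylaryl triflate; no stereocentre is formed.

Step 6
Reactants: 11 4-(methoxymethyl)-3,5-bis(methoxymethoxy)-2-(trimethylsilyl)phenyl trifluoromethanesulfonate; 12 3-methylbut-2-enal (prenal)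
Product: 16 6-(methoxymethyl)-5,7-bis(methoxymethoxy)-2,2-dimethyl-2H-chromene, via aryne 13 (not isolated), via benzoxete 14 (not isolated), via o-quinone methide 15 (not isolated)
Conditions: CsF (3 equiv), 12 (5 equiv), MeCN, rt
Reagents that add atoms: none
Why: Fluoride removes the silyl group and triflate leaves to give aryne 13; the carbonyl oxygen of 12 attacks the aryne carbon remote from the neighbouring OMOM group (future C8a) and the aryl anion that develops next to that OMOM group (future C4a) closes on the carbonyl carbon, a formal [2+2] cycloaddition that gives benzoxete 14. Thermal 4π ring opening of 14 cleaves its O–CH bond to give o-quinone methide 15, whose O=C8a–C4a=C4–C3=C2 array closes by thermal oxa-6π electrocyclisation onto the dimethyl-bearing terminus, which forms the O1–C2 bond, completes the pyran ring and restores the benzene ring. The closest known reaction type is the fluoride-induced reaction of arynes with α,β-unsaturated aldehydes to give 2H-chromenes, an extension of aryne insertion into the C=O bond of aldehydes and formamides. Modes of closure: the transient oxete by polar stepwise [2+2] (4-exo attack of the aryl anion on the activated carbonyl carbon), the pyran by disrotatory 6π electrocyclisation of the (Z)-dienone. No stereocentre results: the CH of 14 is formed racemic and ends as the sp2 carbon C4, and the E and Z isomers of 15 interconvert while only Z can close. The step needs regioselective addition across the unsymmetrical aryne and attack at C=O in preference to C=C; the inductively withdrawing OMOM oxygen ortho to one aryne carbon directs the nucleophilic oxygen to the distal carbon (the known 3-alkoxyaryne bias), the other flank (C8) carries only hydrogen, and the excess of 12 keeps a second aryne from trapping 15.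

Step 7
Reactants: 16 6-(methoxymethyl)-5,7-bis(methoxymethoxy)-2,2-dimethyl-2H-chromene
Product: 18 1-[6-(methoxymethyl)-5,7-bis(methoxymethoxy)-2,2-dimethyl-2H-chromen-8-yl]ethan-1-one, via aryllithium 17 (not isolated)
Conditions: s-BuLi (1.2 equiv), TMEDA, THF, −78 °C; MeC(O)N(OMe)Me, −78 → 0 °C; H2O
Reagents that add atoms: N-methoxy-N-methylacetamide, CC(=O)N(C)OC
Why: Directed ortho-metalation should take place at C8, the only aromatic C–H, which lies between the C7 OMOM group and O1 (the benzylic CH2 is deactivated by its ortho and para oxygen donors), and the aryllithium is acylated once by the Weinreb amide (Weinreb ketone synthesis); no stereocentre is formed.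

Step 8
Reactants: 18 1-[6-(methoxymethyl)-5,7-bis(methoxymethoxy)-2,2-dimethyl-2H-chromen-8-yl]ethan-1-one
Product: 19 1-[5,7-dihydroxy-6-(methoxymethyl)-2,2-dimethyl-2H-chromen-8-yl]ethan-1-one
Conditions: 3 M HCl, MeOH, 40 °C
Reagents that add atoms: none
Why: Acid-catalysed acetal exchange in methanol should cleave both MOM ethers and carry the formaldehyde off as its dimethyl acetal, while the benzylic methyl ether, if it ionises, is re-formed by the solvent; no stereocentre is formed.

Step 9
Reactants: 20 flopropione (1-(2,4,6-trihydroxyphenyl)propan-1-one)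
Product: 21 propionylfilicinic acid (3,5-dihydroxy-4,4-dimethyl-2-propanoylcyclohexa-2,5-dien-1-one)
Conditions: NaOMe (4 equiv), MeI (2.5 equiv), MeOH, 0 °C → rt
Reagents that add atoms: iodomethane, CI
Why: Dearomatising double C-methylation of the acylphloroglucinol polyanion at one unsubstituted ring carbon is the classical entry to acylfilicinic acids, with under- and over-methylated congeners to be removed by chromatography; no stereocentre is formed.

Step 10
Reactants: 19 1-[5,7-dihydroxy-6-(methoxymethyl)-2,2-dimethyl-2H-chromen-8-yl]ethan-1-one; 21 propionylfilicinic acid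
Product: 23 target CNP0153527.0, via o-quinone methide 22 (not isolated)
Conditions: 21 (2 equiv), PPTS (10 mol %), 1,4-dioxane, 4 Å MS, 80 °C
Reagents that add atoms: none
Why: Loss of methanol from the o-hydroxybenzyl ether (pushed by the free C5 hydroxyl, assisted by mild acid) should give the o-quinone methide, to whose exocyclic methylene the nucleophilic ring CH of the vinylogous acid 21 adds (Michael addition) before tautomerisation restores the arene; no stereocentre is formed.

**Compound list**

1 | resorcinol (benzene-1,3-diol) | Oc1cccc(O)c1 | starting material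
2 | 1,3-bis(methoxymethoxy)benzene | COCOc1cccc(OCOC)c1 | intermediate
3 | [2,6-bis(methoxymethoxy)phenyl]lithium (not isolated) | [Li]c1c(OCOC)cccc1OCOC | intermediate
4 | 2-(methoxymethyl)-1,3-bis(methoxymethoxy)benzene | COCc1c(OCOC)cccc1OCOC | intermediate
5 | 2-[4-(methoxymethyl)-3,5-bis(methoxymethoxy)phenyl]-4,4,5,5-tetramethyl-1,3,2-dioxaborolane (not isolated) | COCc1c(OCOC)cc(cc1OCOC)B1OC(C)(C)C(C)(C)O1 | intermediate
6 | 4-(methoxymethyl)-3,5-bis(methoxymethoxy)phenol | COCc1c(OCOC)cc(O)cc1OCOC | intermediate
7 | 2-bromo-4-(methoxymethyl)-3,5-bis(methoxymethoxy)phenol | COCc1c(OCOC)cc(O)c(Br)c1OCOC | intermediate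
8 | [2-bromo-4-(methoxymethyl)-3,5-bis(methoxymethoxy)phenoxy]trimethylsilane (not isolated) | COCc1c(OCOC)cc(O[Si](C)(C)C)c(Br)c1OCOC | intermediate
9 | [3-(methoxymethyl)-2,4-bis(methoxymethoxy)-6-(trimethylsilyloxy)phenyl]lithium (not isolated) | COCc1c(OCOC)cc(O[Si](C)(C)C)c([Li])c1OCOC | intermediate
10 | lithium 4-(methoxymethyl)-3,5-bis(methoxymethoxy)-2-(trimethylsilyl)phenolate (not isolated) | COCc1c(OCOC)cc(O[Li])c([Si](C)(C)C)c1OCOC | intermediate
11 | 4-(methoxymethyl)-3,5-bis(methoxymethoxy)-2-(trimethylsilyl)phenyl trifluoromethanesulfonate | COCc1c(OCOC)cc(OS(=O)(=O)C(F)(F)F)c([Si](C)(C)C)c1OCOC | intermediate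
12 | 3-methylbut-2-enal (prenal) | CC(C)=CC=O | starting material
13 | 4-(methoxymethyl)-3,5-bis(methoxymethoxy)-1,2-didehydrobenzene (aryne, not isolated) | COCC1=C(OCOC)C#CC=C1OCOC | intermediate
14 | racemic 4-(methoxymethyl)-3,5-bis(methoxymethoxy)-2-(2-methylprop-1-enyl)-2H-benzoxete (not isolated) | COCc1c(OCOC)cc2OC(C=C(C)C)c2c1OCOC | intermediate
15 | (6Z)-4-(methoxymethyl)-3,5-bis(methoxymethoxy)-6-(3-methylbut-2-enylidene)cyclohexa-2,4-dien-1-one (not isolated) | COCC1=C(OCOC)/C(=C/C=C(C)C)C(=O)C=C1OCOC | intermediate
16 | 6-(methoxymethyl)-5,7-bis(methoxymethoxy)-2,2-dimethyl-2H-chromene | COCc1c(OCOC)cc2OC(C)(C)C=Cc2c1OCOC | intermediate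
17 | [6-(methoxymethyl)-5,7-bis(methoxymethoxy)-2,2-dimethyl-2H-chromen-8-yl]lithium (not isolated) | COCc1c(OCOC)c([Li])c2OC(C)(C)C=Cc2c1OCOC | intermediate
18 | 1-[6-(methoxymethyl)-5,7-bis(methoxymethoxy)-2,2-dimethyl-2H-chromen-8-yl]ethan-1-one | COCc1c(OCOC)c(C(C)=O)c2OC(C)(C)C=Cc2c1OCOC | intermediate
19 | 1-[5,7-dihydroxy-6-(methoxymethyl)-2,2-dimethyl-2H-chromen-8-yl]ethan-1-one | COCc1c(O)c(C(C)=O)c2OC(C)(C)C=Cc2c1O | intermediate
20 | flopropione (1-(2,4,6-trihydroxyphenyl)propan-1-one) | CCC(=O)c1c(O)cc(O)cc1O | starting material
21 | propionylfilicinic acid (3,5-dihydroxy-4,4-dimethyl-2-propanoylcyclohexa-2,5-dien-1-one) | CCC(=O)C1=C(O)C(C)(C)C(O)=CC1=O | intermediate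
22 | 8-acetyl-7-hydroxy-2,2-dimethyl-6-methylidene-2H-chromen-5(6H)-one (o-quinone methide, not isolated) | C=C1C(=O)C2=C(OC(C)(C)C=C2)C(C(C)=O)=C1O | intermediate
23 | CNP0153527.0 | CCC(=O)C1=C(O)C(C)(C)C(O)=C(Cc2c(O)c3c(c(C(C)=O)c2O)OC(C)(C)C=C3)C1=O | target

**Step count and risks**

Total step count: 10. Longest linear sequence: 9 steps (steps 1 to 8, then step 10); step 9 is a one-step side branch.

The three steps most likely to fail:

Step 6. Regiocontrol of the addition across the aryne may erode, fluoride may induce self-condensation of the enal, or the o-quinone methide may be intercepted before ring closure. The fallback sets out from phenol 6 and comes back to the route at chromene 16. Phenol 6 would be O-alkylated with 3-chloro-3-methylbut-1-yne (CuCl2 cat., DBU, MeCN, 0 °C) to give 2-(methoxymethyl)-1,3-bis(methoxymethoxy)-5-[(2-methylbut-3-yn-2-yl)oxy]benzene F1. Heating F1 in xylene at 140 °C should give 16 by aryl propargyl ether Claisen rearrangement, 1,5-hydrogen shift and oxa-6π ring closure. The two ortho positions of 6 are equivalent, so only one chromene can form.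

Step 7. Deprotonation may take place at the benzylic methylene (followed by Wittig rearrangement) instead of at C8, or the hindered aryllithium may take a proton from the amide instead of being acylated. The fallback sets out from chromene 16 and comes back to the route at 19. Electrophilic iodination (NIS, MeCN, 0 °C) at the only free ring position should give 8-iodo-6-(methoxymethyl)-5,7-bis(methoxymethoxy)-2,2-dimethyl-2H-chromene F2. Stille coupling of F2 with tributyl(1-ethoxyvinyl)stannane (Pd(PPh3)4 cat., toluene, 100 °C) should give 8-(1-ethoxyvinyl)-6-(methoxymethyl)-5,7-bis(methoxymethoxy)-2,2-dimethyl-2H-chromene F3. The conditions of step 8 (aqueous HCl, MeOH) should then hydrolyse the enol ether to the acetyl group and cleave both MOM ethers to give 19.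

Step 10. The o-quinone methide may be consumed by cycloaddition to the chromene double bond of a second molecule or by oligomerisation, and the acid may cause cyclodehydration of the adduct. The fallback sets out from 19 and comes back to the route at target 23. It replaces acid-driven ionisation by base-induced elimination in the presence of the filicinate anion. Treatment of 19 with sodium 4-methylbenzenesulfinate in aqueous formic acid at rt should give 1-{5,7-dihydroxy-2,2-dimethyl-6-[(4-methylphenyl)sulfonylmethyl]-2H-chromen-8-yl}ethan-1-one F4. Stirring F4 with 21 and Cs2CO3 in MeCN at rt should release 22 slowly by 1,4-elimination of sulfinate from the phenoxide; the anion of 21 traps it, and acidification should give 23.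

**Further compounds**

F1 | step 6 | 2-(methoxymethyl)-1,3-bis(methoxymethoxy)-5-[(2-methylbut-3-yn-2-yl)oxy]benzene | COCc1c(OCOC)cc(OC(C)(C)C#C)cc1OCOC
F2 | step 7 | 8-iodo-6-(methoxymethyl)-5,7-bis(methoxymethoxy)-2,2-dimethyl-2H-chromene | COCc1c(OCOC)c(I)c2OC(C)(C)C=Cc2c1OCOC
F3 | step 7 | 8-(1-ethoxyvinyl)-6-(methoxymethyl)-5,7-bis(methoxymethoxy)-2,2-dimethyl-2H-chromene | COCc1c(OCOC)c(C(=C)OCC)c2OC(C)(C)C=Cc2c1OCOC
F4 | step 10 | 1-{5,7-dihydroxy-2,2-dimethyl-6-[(4-methylphenyl)sulfonylmethyl]-2H-chromen-8-yl}ethan-1-one | Cc1ccc(cc1)S(=O)(=O)Cc1c(O)c(C(C)=O)c2OC(C)(C)C=Cc2c1O
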